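The flavanone ring C is opened at the aryl ether bond O1–C8a, because O1 bridges ring A and the benzylic stereocentre C2 and can therefore be attached to C8a without touching any bond at C2. A palladium-catalysed intramolecular etherification of a ring A bromide by the preformed (S)-carbinol closes ring C with the configuration intact. The C4 carbonyl is carried as an exocyclic CH2, so no aldol-type fragmentation or elimination can occur under base. The cyclisation substrate is an octa-O-benzyl (S)-homoallylic alcohol, assembled by catalytic asymmetric allylboration of a luteolin-8-yl benzaldehyde with a 2-(2-bromoaryl)allyl boronate. Alkene cleavage and hydrogenolysis finish the synthesis.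

Key step: step 14

Remark 1: all eight phenols, including the two chelated 5-OH groups, are carried as benzyl ethers, so that the C2 hydroxyl is the only nucleophile in the ring closure and a single neutral hydrogenolysis ends the route. "LutBn4" denotes the 5,7-bis(benzyloxy)-2-[3,4-bis(benzyloxy)phenyl]-4-oxo-4H-chromen-8-yl group.

Remark 2: the (S)-enantiomer of the phosphoric acid in step 13 is assigned by analogy with aryl aldehyde allylborations ((R)-acid giving R-carbinols of the same priority pattern O > aryl > CH2 > H). The configuration of 17 would be verified (Mosher esters) before step 14, and the other catalyst enantiomer used if required.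

Step 1
Reactants: 1 luteolin
Product: 2 5,7-bis(benzyloxy)-2-[3,4-bis(benzyloxy)phenyl]-4H-chromen-4-one (tetra-O-benzylluteolin)
Conditions: BnBr (excess), K2CO3, DMF, 80 °C
Reagents that add atoms: benzyl bromide, BrCc1ccccc1
Why: Williamson etherification of all four phenols; the hydrogen-bonded 5-OH is the least reactive, hence excess halide and heat, and its protection later steers iodination to C8 and keeps phenoxides out of the palladium chemistry.

Step 2
Reactants: 2 tetra-O-benzylluteolin
Product: 3 5,7-bis(benzyloxy)-2-[3,4-bis(benzyloxy)phenyl]-8-iodo-4H-chromen-4-one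
Conditions: NIS, TFA (cat.), CH2Cl2, 0 °C to rt
Reagents that add atoms: N-iodosuccinimide, O=C1CCC(=O)N1I
Why: Electrophilic aromatic iodination of the most electron-rich ring (ring A of the flavone, three oxygen donors); with O5 alkylated, 5,7-dialkoxyflavones react at C8 (para to the 5-alkoxy group) in preference to C6, which lies between two benzyloxy groups.

Step 3
Reactants: 4 3-bromo-4,5-dihydroxybenzaldehyde
Product: 5 3,4-bis(benzyloxy)-5-bromobenzaldehyde
Conditions: BnBr, K2CO3, DMF, 60 °C
Reagents that add atoms: benzyl bromide, BrCc1ccccc1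
Why: Williamson etherification of the catechol; the aldehyde and the aryl bromide are inert to carbonate and benzyl bromide.

Step 4
Reactants: 5 3,4-bis(benzyloxy)-5-bromobenzaldehyde
Product: 6 3,4-bis(benzyloxy)-5-(4,4,5,5-tetramethyl-1,3,2-dioxaborolan-2-yl)benzaldehyde
Conditions: B2pin2, PdCl2(dppf), KOAc, 1,4-dioxane, 90 °C
Reagents that add atoms: bis(pinacolato)diboron, CC1(C)OB(OC1(C)C)B1OC(C)(C)C(C)(C)O1
Why: Miyaura borylation of the aryl bromide; the weak acetate base does not promote homocoupling and the aldehyde is tolerated.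

Step 5
Reactants: 3 8-iodo-tetra-O-benzylluteolin; 6 3,4-bis(benzyloxy)-5-(pinacolboryl)benzaldehyde
Product: 7 3,4-bis(benzyloxy)-5-(LutBn4)benzaldehyde
Conditions: Pd(OAc)2, SPhos, K3PO4, toluene/H2O, 90 °C
Reagents that add atoms: none
Why: Suzuki–Miyaura cross-coupling forming the C8–C5' biaryl bond (tri-ortho-substituted), for which the bulky dialkylbiaryl phosphine is suited; the iodide sits on the electron-rich flavone and boron on the benzaldehyde partner, which is less prone to protodeboronation.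

Step 6
Reactants: 8 5-bromobenzene-1,3-diol
Product: 9 1,3-bis(benzyloxy)-5-bromobenzene
Conditions: BnBr, K2CO3, DMF, 60 °C
Reagents that add atoms: benzyl bromide, BrCc1ccccc1
Why: Williamson etherification of both phenols.

Step 7
Reactants: 9 1,3-bis(benzyloxy)-5-bromobenzene
Product: 10 1,5-bis(benzyloxy)-3-bromo-2-iodobenzene
Conditions: NIS (1.0 equiv), TFA (cat.), MeCN, 0 °C to rt
Reagents that add atoms: N-iodosuccinimide, O=C1CCC(=O)N1I
Why: Electrophilic aromatic iodination; resorcinol diethers are attacked para to one alkoxy group and ortho to the other, i.e. next to bromine, in preference to the position flanked by both benzyloxy groups, which puts iodine where the side chain must be attached.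

Step 8
Reactants: 10 1,5-bis(benzyloxy)-3-bromo-2-iodobenzene
Product: 12 ethyl 2-[4,6-bis(benzyloxy)-2-bromophenyl]-2-oxoacetate, via arylmagnesium chloride 11 (not isolated)
Conditions: i-PrMgCl·LiCl, THF, −40 °C; then cannulated into (CO2Et)2 (excess), THF, −78 °C; aq. NH4Cl
Reagents that add atoms: isopropylmagnesium chloride–lithium chloride, CC(C)[Mg]Cl.[Li+].[Cl-] (magnesium and chlorine of 11); diethyl oxalate, CCOC(=O)C(=O)OCC
Why: Iodine–magnesium exchange is far faster at C–I than at C–Br at low temperature (where the ortho-bromo arylmagnesium does not eliminate), and the arylmagnesium acylates excess diethyl oxalate once (Grignard addition giving a stable tetrahedral adduct) to deliver the aryl glyoxylate.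

Step 9
Reactants: 12 ethyl 2-[4,6-bis(benzyloxy)-2-bromophenyl]-2-oxoacetate
Product: 13 ethyl 2-[4,6-bis(benzyloxy)-2-bromophenyl]prop-2-enoate
Conditions: Ph3PCH3Br, KN(SiMe3)2, THF, 0 °C; then 12, −78 °C to rt
Reagents that add atoms: methyltriphenylphosphonium bromide, C[P+](c1ccccc1)(c1ccccc1)c1ccccc1.[Br-]
Why: Wittig methylenation; the ketone carbonyl of an aryl glyoxylate is highly electrophilic and cannot enolise, so the small non-stabilised ylide should add to it selectively over the ester.

Step 10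
Reactants: 13 ethyl 2-[4,6-bis(benzyloxy)-2-bromophenyl]prop-2-enoate
Product: 14 2-[4,6-bis(benzyloxy)-2-bromophenyl]prop-2-en-1-ol
Conditions: i-Bu2AlH, CH2Cl2, −78 °C; aq. potassium sodium tartrate
Reagents that add atoms: none
Why: 1,2-Reduction of the acrylate ester by the aluminium hydride at low temperature gives the allylic alcohol and leaves the aryl bromide, the benzyl ethers and the 1,1-disubstituted alkene untouched.

Step 11
Reactants: 14 2-[4,6-bis(benzyloxy)-2-bromophenyl]prop-2-en-1-ol
Product: 15 2-[4,6-bis(benzyloxy)-2-bromophenyl]prop-2-en-1-yl methyl carbonate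
Conditions: ClCO2Me, pyridine, CH2Cl2, 0 °C
Reagents that add atoms: methyl chloroformate, COC(=O)Cl
Why: O-Acylation of the primary allylic alcohol to the methyl carbonate, the leaving group needed for copper-catalysed allylic borylation.

Step 12
Reactants: 15 2-[4,6-bis(benzyloxy)-2-bromophenyl]prop-2-en-1-yl methyl carbonate
Product: 16 2-{2-[4,6-bis(benzyloxy)-2-bromophenyl]prop-2-en-1-yl}-4,4,5,5-tetramethyl-1,3,2-dioxaborolane
Conditions: B2pin2, CuCl (cat.), Xantphos (cat.), KOt-Bu (cat.), THF, rt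
Reagents that add atoms: bis(pinacolato)diboron, CC1(C)OB(OC1(C)C)B1OC(C)(C)C(C)(C)O1
Why: Copper-catalysed allylic borylation: a boryl–copper species generated from CuOt-Bu and B2pin2 displaces the carbonate (formal SN2'); the two CH2 termini of the 2-arylallyl unit are equivalent, so no regiochemical issue arises, and at room temperature the aryl bromide is not engaged.

Step 13
Reactants: 7 3,4-bis(benzyloxy)-5-(LutBn4)benzaldehyde; 16 2-arylallyl pinacol boronate
Product: 17 (1S)-1-[3,4-bis(benzyloxy)-5-(LutBn4)phenyl]-3-[4,6-bis(benzyloxy)-2-bromophenyl]but-3-en-1-ol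
Conditions: (S)-3,3'-bis(2,4,6-triisopropylphenyl)-1,1'-binaphthyl-2,2'-diyl hydrogen phosphate [(S)-TRIP] (10 mol%), 4 Å MS, toluene, −30 °C; aqueous work-up
Reagents that add atoms: none
Why: Chiral phosphoric acid-catalysed allylboration of an aryl aldehyde through a closed six-membered chair transition state in which the acid hydrogen-bonds to a boronate oxygen and the formyl C–H; the (S)-catalyst is expected to deliver the allyl unit to the Si face of the aldehyde and so set the S carbinol, the only stereocentre of the target.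

Step 14
Reactants: 17 (1S)-1-[3,4-bis(benzyloxy)-5-(LutBn4)phenyl]-3-[4,6-bis(benzyloxy)-2-bromophenyl]but-3-en-1-ol
Product: 18 (2S)-5,7-bis(benzyloxy)-2-[3,4-bis(benzyloxy)-5-(LutBn4)phenyl]-4-methylidene-3,4-dihydro-2H-chromene (4-methylene flavan)
Conditions: Pd(OAc)2 (5 mol%), rac-2-(di-tert-butylphosphino)-1,1'-binaphthyl (6 mol%), Cs2CO3, toluene (dilute), 80 °C
Reagents that add atoms: none
Why: Zerovalent palladium, formed in situ from Pd(OAc)2 and the phosphine, inserts into the C8a–Br bond of ring A; Cs2CO3 then converts the C2 hydroxyl into a palladium-bound alkoxide with loss of bromide, and C–O reductive elimination from the seven-membered aryl(alkoxo)palladium chelate forms O1–C8a. The closest known reaction type is the Buchwald–Hartwig-type intramolecular etherification of aryl halides with secondary alcohols to chromans, which leaves the carbinol configuration intact. Ring C, the only ring formed, closes in a six-membered exo mode: the alkoxide oxygen bonds to the ring A carbon C8a and the departing bromide lies outside the new ring. No stereocentre is created; the S configuration at C2 is carried over because none of its four bonds is made or broken, and with C4 present as a methylene there is no carbonyl through which retro-aldol, dehydration or ring-opening could scramble it. The selectivity needed is C–O reductive elimination over β-hydride elimination of the benzylic alkoxide (which would oxidise the carbinol and debrominate ring A); it is secured by the bulky electron-rich phosphine, helped in the substrate by the ortho-alkenyl group on the arylpalladium unit and the short tether, while the full set of benzyl ethers leaves the C2 hydroxyl as the only nucleophile and C8a–Br as the only site of oxidative addition.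

Step 15
Reactants: 18 (2S)-4-methylene flavan
Product: 20 (2S)-5,7-bis(benzyloxy)-2-[3,4-bis(benzyloxy)-5-(LutBn4)phenyl]-2,3-dihydro-4H-chromen-4-one (octa-O-benzyl flavanone), via vicinal diol 19 (not isolated)
Conditions: OsO4 (cat.), NaIO4, 2,6-lutidine, 1,4-dioxane/H2O, rt
Reagents that add atoms: osmium tetroxide, O=[Os](=O)(=O)=O (oxygens of 19 and 20); sodium periodate, [Na+].[O-]I(=O)(=O)=O (terminal oxidant that restores OsO4)
Why: Lemieux–Johnson oxidation: OsO4 dihydroxylates the only isolated alkene (the chromenone C2–C3 bond is electron-poor and part of an aromatic pyranone) and NaIO4 cleaves the diol to the C4 ketone while regenerating OsO4; the C4 carbinol centre of 19 is destroyed again and the buffered, near-neutral medium leaves C2 untouched.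

Step 16
Reactants: 20 (2S)-octa-O-benzyl flavanone
Product: 21 (2S)-2-{3,4-dihydroxy-5-[2-(3,4-dihydroxyphenyl)-5,7-dihydroxy-4-oxo-4H-chromen-8-yl]phenyl}-5,7-dihydroxy-2,3-dihydro-4H-chromen-4-one (CNP0224656.1)
Conditions: H2 (1 atm), Pd(OH)2/C, THF/MeOH, rt
Reagents that add atoms: none
Why: Catalytic hydrogenolysis removes all eight benzyl ethers under neutral conditions that cannot open ring C by β-elimination, so the S configuration at C2 set in step 13 reaches the target unchanged.

Compound list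

1 | luteolin | O=c1cc(-c2ccc(O)c(O)c2)oc2cc(O)cc(O)c12 | starting material
2 | 5,7-bis(benzyloxy)-2-[3,4-bis(benzyloxy)phenyl]-4H-chromen-4-one | O=c1cc(-c2ccc(OCc9ccccc9)c(OCc9ccccc9)c2)oc2cc(OCc9ccccc9)cc(OCc9ccccc9)c12 | intermediate
3 | 5,7-bis(benzyloxy)-2-[3,4-bis(benzyloxy)phenyl]-8-iodo-4H-chromen-4-one | O=c1cc(-c2ccc(OCc9ccccc9)c(OCc9ccccc9)c2)oc2c(I)c(OCc9ccccc9)cc(OCc9ccccc9)c12 | intermediate
4 | 3-bromo-4,5-dihydroxybenzaldehyde | O=Cc1cc(O)c(O)c(Br)c1 | starting material
5 | 3,4-bis(benzyloxy)-5-bromobenzaldehyde | O=Cc1cc(OCc9ccccc9)c(OCc9ccccc9)c(Br)c1 | intermediate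
6 | 3,4-bis(benzyloxy)-5-(4,4,5,5-tetramethyl-1,3,2-dioxaborolan-2-yl)benzaldehyde | O=Cc1cc(OCc9ccccc9)c(OCc9ccccc9)c(B2OC(C)(C)C(C)(C)O2)c1 | intermediate
7 | 3,4-bis(benzyloxy)-5-{5,7-bis(benzyloxy)-2-[3,4-bis(benzyloxy)phenyl]-4-oxo-4H-chromen-8-yl}benzaldehyde | O=Cc2cc(OCc9ccccc9)c(OCc9ccccc9)c(-c3c(OCc9ccccc9)cc(OCc9ccccc9)c4c(=O)cc(-c5ccc(OCc9ccccc9)c(OCc9ccccc9)c5)oc34)c2 | intermediate
8 | 5-bromobenzene-1,3-diol | Oc1cc(O)cc(Br)c1 | starting material
9 | 1,3-bis(benzyloxy)-5-bromobenzene | Brc1cc(OCc9ccccc9)cc(OCc9ccccc9)c1 | intermediate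
10 | 1,5-bis(benzyloxy)-3-bromo-2-iodobenzene | Ic1c(Br)cc(OCc9ccccc9)cc1OCc9ccccc9 | intermediate
11 | [4,6-bis(benzyloxy)-2-bromophenyl]magnesium chloride (LiCl complex) | Cl[Mg]c1c(Br)cc(OCc9ccccc9)cc1OCc9ccccc9 | intermediate (not isolated)
12 | ethyl 2-[4,6-bis(benzyloxy)-2-bromophenyl]-2-oxoacetate | CCOC(=O)C(=O)c1c(Br)cc(OCc9ccccc9)cc1OCc9ccccc9 | intermediate
13 | ethyl 2-[4,6-bis(benzyloxy)-2-bromophenyl]prop-2-enoate | CCOC(=O)C(=C)c1c(Br)cc(OCc9ccccc9)cc1OCc9ccccc9 | intermediate
14 | 2-[4,6-bis(benzyloxy)-2-bromophenyl]prop-2-en-1-ol | OCC(=C)c1c(Br)cc(OCc9ccccc9)cc1OCc9ccccc9 | intermediate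
15 | 2-[4,6-bis(benzyloxy)-2-bromophenyl]prop-2-en-1-yl methyl carbonate | COC(=O)OCC(=C)c1c(Br)cc(OCc9ccccc9)cc1OCc9ccccc9 | intermediate
16 | 2-{2-[4,6-bis(benzyloxy)-2-bromophenyl]prop-2-en-1-yl}-4,4,5,5-tetramethyl-1,3,2-dioxaborolane | C=C(CB2OC(C)(C)C(C)(C)O2)c1c(Br)cc(OCc9ccccc9)cc1OCc9ccccc9 | intermediate
17 | (1S)-1-{3,4-bis(benzyloxy)-5-[5,7-bis(benzyloxy)-2-(3,4-bis(benzyloxy)phenyl)-4-oxo-4H-chromen-8-yl]phenyl}-3-[4,6-bis(benzyloxy)-2-bromophenyl]but-3-en-1-ol | C=C(C[C@H](O)c2cc(OCc9ccccc9)c(OCc9ccccc9)c(-c3c(OCc9ccccc9)cc(OCc9ccccc9)c4c(=O)cc(-c5ccc(OCc9ccccc9)c(OCc9ccccc9)c5)oc34)c2)c1c(Br)cc(OCc9ccccc9)cc1OCc9ccccc9 | intermediate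
18 | (2S)-5,7-bis(benzyloxy)-2-{3,4-bis(benzyloxy)-5-[5,7-bis(benzyloxy)-2-(3,4-bis(benzyloxy)phenyl)-4-oxo-4H-chromen-8-yl]phenyl}-4-methylidene-3,4-dihydro-2H-chromene | C=C1C[C@@H](c2cc(OCc9ccccc9)c(OCc9ccccc9)c(-c3c(OCc9ccccc9)cc(OCc9ccccc9)c4c(=O)cc(-c5ccc(OCc9ccccc9)c(OCc9ccccc9)c5)oc34)c2)Oc2cc(OCc9ccccc9)cc(OCc9ccccc9)c21 | intermediate
19 | (2S)-5,7-bis(benzyloxy)-2-{3,4-bis(benzyloxy)-5-[5,7-bis(benzyloxy)-2-(3,4-bis(benzyloxy)phenyl)-4-oxo-4H-chromen-8-yl]phenyl}-4-(hydroxymethyl)-3,4-dihydro-2H-chromen-4-ol (both C4 epimers) | OCC1(O)C[C@@H](c2cc(OCc9ccccc9)c(OCc9ccccc9)c(-c3c(OCc9ccccc9)cc(OCc9ccccc9)c4c(=O)cc(-c5ccc(OCc9ccccc9)c(OCc9ccccc9)c5)oc34)c2)Oc2cc(OCc9ccccc9)cc(OCc9ccccc9)c21 | intermediate (not isolated)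
20 | (2S)-5,7-bis(benzyloxy)-2-{3,4-bis(benzyloxy)-5-[5,7-bis(benzyloxy)-2-(3,4-bis(benzyloxy)phenyl)-4-oxo-4H-chromen-8-yl]phenyl}-2,3-dihydro-4H-chromen-4-one | O=C1C[C@@H](c2cc(OCc9ccccc9)c(OCc9ccccc9)c(-c3c(OCc9ccccc9)cc(OCc9ccccc9)c4c(=O)cc(-c5ccc(OCc9ccccc9)c(OCc9ccccc9)c5)oc34)c2)Oc2cc(OCc9ccccc9)cc(OCc9ccccc9)c21 | intermediate
21 | (2S)-2-{3,4-dihydroxy-5-[2-(3,4-dihydroxyphenyl)-5,7-dihydroxy-4-oxo-4H-chromen-8-yl]phenyl}-5,7-dihydroxy-2,3-dihydro-4H-chromen-4-one (CNP0224656.1) | O=C1C[C@@H](c2cc(O)c(O)c(-c3c(O)cc(O)c4c(=O)cc(-c5ccc(O)c(O)c5)oc34)c2)Oc2cc(O)cc(O)c21 | target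

Total step count: 16.
Longest linear sequence: 11 steps (steps 6 to 16, from 5-bromobenzene-1,3-diol).

Steps most likely to fail

1. Step 14 (ring closure). What may go wrong: after oxidative addition the palladium alkoxide undergoes β-hydride elimination instead of C–O reductive elimination, which oxidises the benzylic carbinol and hydrodebrominates ring A. The palladium hydride so formed may also move the exocyclic double bond into ring C. Fallback: close ring C from the other side, forming O1–C2 with inversion. It sets out from aldehyde 7 (with boronate 16). Allylboration under the (R)-enantiomer of the phosphoric acid gives (1R)-1-[3,4-bis(benzyloxy)-5-(LutBn4)phenyl]-3-[4,6-bis(benzyloxy)-2-bromophenyl]but-3-en-1-ol F1. Miyaura borylation (B2pin2, PdCl2(dppf), KOAc, 1,4-dioxane, 90 °C; weak base and a ligand that does not promote C–O coupling) converts C8a–Br into the aryl pinacol boronate F2. Oxidation (NaBO3·4H2O, THF/H2O, rt) gives the (1R)-phenol alcohol F3. Mitsunobu cyclisation (PPh3, DIAD, THF, 0 °C) displaces the activated carbinol by the phenol with inversion and comes back to the route at 18.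

2. Step 13 (asymmetric allylboration). What may go wrong: poor facial selectivity or a competing uncatalysed addition, because the aldehyde is large, its chromenone carbonyl can sequester the acid, and the boronate carries a twisted, di-ortho-substituted aryl group on the central allyl carbon. Fallback: set the stereocentre by ketone reduction instead of C–C bond formation. It sets out from 17 of insufficient enantiomeric purity. Dess–Martin periodinane (NaHCO3, CH2Cl2, 0 °C) gives the β,γ-unsaturated aryl ketone 1-[3,4-bis(benzyloxy)-5-(LutBn4)phenyl]-3-[4,6-bis(benzyloxy)-2-bromophenyl]but-3-en-1-one F4. Corey–Bakshi–Shibata reduction ((R)-2-methyl-CBS-oxazaborolidine, catecholborane, toluene, −78 °C, chosen to spare the alkene) comes back to the route at 17 as the S carbinol.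

3. Step 16 (global hydrogenolysis). What may go wrong: incomplete removal of the eight benzyl ethers, or over-reduction (saturation of the C2–C3 double bond of the luteolin unit, hydrogenolysis of the benzylic C2–O1 bond of ring C). Fallback: non-reductive Lewis-acid debenzylation, setting out from 20 and arriving directly at 21, with BCl3 and pentamethylbenzene (CH2Cl2, −78 °C), the arene trapping the benzyl cations; no new intermediate is made.

Further compounds

F1 | step 14 | (1R)-1-{3,4-bis(benzyloxy)-5-[5,7-bis(benzyloxy)-2-(3,4-bis(benzyloxy)phenyl)-4-oxo-4H-chromen-8-yl]phenyl}-3-[4,6-bis(benzyloxy)-2-bromophenyl]but-3-en-1-ol | C=C(C[C@@H](O)c2cc(OCc9ccccc9)c(OCc9ccccc9)c(-c3c(OCc9ccccc9)cc(OCc9ccccc9)c4c(=O)cc(-c5ccc(OCc9ccccc9)c(OCc9ccccc9)c5)oc34)c2)c1c(Br)cc(OCc9ccccc9)cc1OCc9ccccc9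
F2 | step 14 | (1R)-1-{3,4-bis(benzyloxy)-5-[5,7-bis(benzyloxy)-2-(3,4-bis(benzyloxy)phenyl)-4-oxo-4H-chromen-8-yl]phenyl}-3-[4,6-bis(benzyloxy)-2-(4,4,5,5-tetramethyl-1,3,2-dioxaborolan-2-yl)phenyl]but-3-en-1-ol | C=C(C[C@@H](O)c2cc(OCc9ccccc9)c(OCc9ccccc9)c(-c3c(OCc9ccccc9)cc(OCc9ccccc9)c4c(=O)cc(-c5ccc(OCc9ccccc9)c(OCc9ccccc9)c5)oc34)c2)c1c(B7OC(C)(C)C(C)(C)O7)cc(OCc9ccccc9)cc1OCc9ccccc9
F3 | step 14 | (1R)-1-{3,4-bis(benzyloxy)-5-[5,7-bis(benzyloxy)-2-(3,4-bis(benzyloxy)phenyl)-4-oxo-4H-chromen-8-yl]phenyl}-3-[4,6-bis(benzyloxy)-2-hydroxyphenyl]but-3-en-1-ol | C=C(C[C@@H](O)c2cc(OCc9ccccc9)c(OCc9ccccc9)c(-c3c(OCc9ccccc9)cc(OCc9ccccc9)c4c(=O)cc(-c5ccc(OCc9ccccc9)c(OCc9ccccc9)c5)oc34)c2)c1c(O)cc(OCc9ccccc9)cc1OCc9ccccc9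
F4 | step 13 | 1-{3,4-bis(benzyloxy)-5-[5,7-bis(benzyloxy)-2-(3,4-bis(benzyloxy)phenyl)-4-oxo-4H-chromen-8-yl]phenyl}-3-[4,6-bis(benzyloxy)-2-bromophenyl]but-3-en-1-one | C=C(CC(=O)c2cc(OCc9ccccc9)c(OCc9ccccc9)c(-c3c(OCc9ccccc9)cc(OCc9ccccc9)c4c(=O)cc(-c5ccc(OCc9ccccc9)c(OCc9ccccc9)c5)oc34)c2)c1c(Br)cc(OCc9ccccc9)cc1OCc9ccccc9
F0 | step 16 | none | none
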